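**The stall.** At 3.7 h the south run holds 0.187 M of target, 23.4% of its starting material. I write the balance of that limiting reagent, charged at 0.800 M against 2.00 M of partner, with three terms, namely what remains, what is target, and what was target and has gone, and the north-west run shows this third term at work. Its excess of target over the south run shrinks from 0.400 M to 0.106 M, which I read as a roughly pseudo-first-order drain of 0.359 /h.

| setting | south | north | north-west | north-east | south-west |
|---|---|---|---|---|---|
| starting material | 0.800 M | 0.320 M | 0.800 M | 0.800 M | 0.800 M |
| partner | 2.00 M | 1.52 M | 2.00 M | 2.00 M | 2.00 M |
| free catalyst | 0.0160 M | 0.0160 M | 0.0160 M | 0.00800 M | 0.00350 M |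
| target |  |  | 0.400 M |  |  |
| time |  |  |  |  | 3.7 h |

| run | time / h | [target] / M |
|---|---|---|
| south run | 0.15 | 0.015 |
| south run | 0.23 | 0.026 |
| south run | 0.37 | 0.038 |
| south run | 0.59 | 0.063 |
| south run | 0.93 | 0.094 |
| south run | 1.5 | 0.135 |
| south run | 2.3 | 0.167 |
| south run | 3.7 | 0.187 |
| north run | 0.15 | 0.008 |
| north run | 0.23 | 0.010 |
| north run | 0.37 | 0.025 |
| north run | 0.59 | 0.039 |
| north run | 0.93 | 0.039 |
| north run | 1.5 | 0.067 |
| north run | 2.3 | 0.080 |
| north run | 3.7 | 0.091 |
| north-west run | 0.15 | 0.385 |
| north-west run | 0.23 | 0.378 |
| north-west run | 0.37 | 0.377 |
| north-west run | 0.59 | 0.363 |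
| north-west run | 0.93 | 0.354 |
| north-west run | 1.5 | 0.333 |
| north-west run | 2.3 | 0.313 |
| north-west run | 3.7 | 0.293 |
| north-east run | 0.15 | 0.006 |
| north-east run | 0.23 | 0.019 |
| north-east run | 0.37 | 0.027 |
| north-east run | 0.59 | 0.045 |
| north-east run | 0.93 | 0.063 |
| north-east run | 1.5 | 0.088 |
| north-east run | 2.3 | 0.113 |
| north-east run | 3.7 | 0.130 |

(readings scatter by 0.004 M)

- Overall: starting material + partner -> target, with free catalyst as catalyst.
- Constant volume, constant temperature.
- Readings of a species count what is bound in complexes too.
- An order is taken over about fifteen percent of the charge, up and down.

- the exponent of [free catalyst] in the starting rate at the charge of the south run (at the point where two percent of the starting material have become target)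
- target in the south-west run at 3.7 h, as a share of the starting material charged

**The neighbour.** The north-east run differs from the south run in its free catalyst, 0.00800 M against 0.0160 M, and ends at 0.130 M. In the south run the drain takes 0.0671 M/h at the end, while the net rise over the last interval is 0.0143 M/h. In the north-east run the same figures are 0.0467 M/h and 0.0121 M/h. The sum of drain and net rise is the feed of new target late in each run, and the south run, which ends higher, has the greater feed, 0.0814 M/h against 0.0588 M/h in the north-east run.

**My rule.** I assume two routes, one proportional to free catalyst and one needing none. The catalyst-borne share, the fraction of the rate that follows free catalyst, is then the fractional loss of rate divided by the fractional loss of catalyst, and if I take the early readings at 0.93 h, 0.063 M in the north-east run against 0.094 M in the south run, as the ratio of rates, it reads 0.660. On a straight line, that share is also the local exponent at the south charge. A first-order drain keeps target proportional to feed, so I apply the rule to the final readings, where the share is 0.610. The south-west run should then retain 0.524 of the south target, which is 12.2% of its charge.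

**The forecast.** It gives an order of 0.55 (0.45 to 0.68) and 10.3% (8.5% to 12.5%), on the ground that “most catalyst sits in an off-cycle dimer-like reservoir”. My two numbers differ from it, both higher.

**The result.** The south-west run gives 12.6% of its charge as target, and the order is 0.65, beside my share of 0.660.

    free catalyst + starting material → catalyst-substrate complex (13.32 /M/h)
    catalyst-substrate complex + partner → loaded catalyst (9.036 /M/h)
    loaded catalyst → target + free catalyst (43.20 /h)
    target + partner → side product (0.2552 /M/h)
    starting material + partner → target (0.03287 /M/h)

The last step of this scheme runs without catalyst, at 0.0526 M/h on the south charge. Put through the same rule, the south-west target of 0.101 M against the south reading gives a catalyst-borne share of 0.590 at 3.7 h.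

(The readings are simulated on assumed constants; the scatter is artificial.)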